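# Proposed total synthesis of (+)-methylphelligrin A (17)

Flavanone numbering is used throughout: O1, C2, C3, C4, C4a, C5 to C8, C8a. Ring A is the benzo ring and ring C the heterocycle. Ring B is the 4-hydroxyphenyl group on C2 (C1' to C6'), and ring D is the arene of the 2-hydroxybenzyl group.

## Analysis of the target

Compound 17 is a flavanone, a 2,3-dihydrochromen-4-one made of ring A (C4a, C5, C6, C7, C8, C8a) and ring C (O1, C2, C3, C4, C4a, C8a). It carries ring B on C2 and a 2-hydroxybenzyl group (CH2 plus ring D) on C6.

The only stereocentre is C2. The SMILES string fixes it as (R), the mirror image of the common (2S) flavanones, so no chiral-pool flavanone helps. C2 is a benzylic ether carbon β to the C4 ketone. Base opens ring C by E1cB to the achiral chalcone, and strong acid ionises C2–O1 with the help of the para oxygen of ring B. C2 should therefore be set late and then see only neutral conditions.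

The hard part is ring A. Five of its six carbons are substituted, and its three oxygens are all different: O1 on C8a is tied into ring C, C5 bears a free chelated OH, and C7 bears OMe. In a phloroglucinol-based synthesis C6 and C8 are almost equally nucleophilic, and the oxygens on C5 and C8a are almost equally able to close ring C. Benzylation, methylation and cyclisation would each have to win a regiochemical contest, and the 6-benzyl and 8-benzyl series interconvert through the chalcone.

The feature that invites the chosen move is the run C5(OH)–C6(CH2Ar)–C7(OMe)–C8(H) of ring A, closed by the C8a=C4a bond that ring A shares with ring C. Phenol, alkyl, alkoxy, hydrogen is exactly the pattern that the benzannulation of a vinylketene with an alkynyl ether writes around a new benzene ring. C8a=C4a, flanked by O1 and C4=O, is the C2=C3 bond of a 4-pyranone. The three phenols and the doubly benzylic CH2 call for one common protecting group that is removed in a single neutral step.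

## Retrosynthetic reasoning

**17 ⇒ 16.** The last step only uncovers the phenols. The three O–CH2Ph bonds of 16 (on O5, O4' and the oxygen of ring D) are cut together by hydrogenolysis. This deprotection is neither acidic nor basic, so C2 is not endangered. One kind of protecting group keeps it to one step.

**16 ⇒ 14 + 15.** The C2–C1' bond is cut, not the O1–C2 bond. Forming O1–C2 is a reversible oxa-Michael addition whose reverse reaction racemises the product. Forming C2–C1' by 1,4-addition of an aryl–metal species to the flat chromone 14 is irreversible. It brings in all of ring B from the catalogue boronic acid 15 and sets the only stereocentre under catalyst control in the last skeletal step. Everything before it is achiral, so nothing can racemise during the light and heat of the ring construction.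

**14 ⇒ 13.** Only the O5–benzyl bond is cut. The peri-hydroxy ketone of 13 is an acetylacetonate-like chelator and a proton source for aryl–rhodium species, so it is masked with the group that leaves anyway in the last step.

**13 ⇒ 8 + 5 (key disconnection).** Ring A is taken apart completely. The bonds C5–C6, C7–C8 and C4a–C5 are cut, and so is C8–C8a, through the Wolff shift. C6, C7, the OMe group, the CH2 group and ring D go to ynol ether 5. C5 and C8 go to the diazoacetyl group of 8, and C4a and C8a are C3 and C2 of its 4-pyranone ring.

- **What is gained.** O1 is already in ring C, so the contest between the two oxygens for ring closure disappears. The polarity of the ynol ether decides C6 against C8. The OMe group arrives as OMe and the phenol as OH, so no O-selective methylation is needed.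
- **What the forward reaction must do.** It has to run a cascade of Wolff rearrangement, [2+2] cycloaddition, 4π opening and 6π closure.
- **In one sentence.** Irradiating pyranonyl diazomethyl ketone 8 with ynol ether 5 builds ring A of chromone 13. This is not the chalcone route.

**8 ⇒ 6.** The bond between the carboxyl carbon and the diazo carbon is cut. The forward reaction is acylation of a diazoalkane by acid chloride 7, made in the flask from the catalogue 4-pyranone acid 6. The precursor of the key step is thus one operation from a purchased compound.

**5 ⇒ 1 + 2.** The propargylic C–C bond is cut. Acetylide 4 is generated from 1 through enol ether 3 in one flask and alkylated by benzylic bromide 2, which brings ring D and the CH2 group.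

## Alternatives that were turned down

**Alternative 1:** the textbook route. The disconnections are O1–C2 and the Cα=Cβ bond. The forward sequence is Claisen–Schmidt condensation of the acetophenone A1 to the 2'-hydroxychalcone A2, followed by intramolecular oxa-Michael closure. It was turned down for three structural reasons.
- A2 has two different free phenols ortho to the carbonyl group. Closure through the one next to the benzyl group puts that group on C8. Both closures are reversible, so the outcome is a thermodynamic mixture unless one phenol is protected selectively, which costs steps.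
- The catalysts that close an unactivated 2'-hydroxychalcone also reopen the product, so enantiomeric purity erodes. The known remedy, an extra ester on Cα that is removed later, adds more steps.
- A1 itself requires mono-C-benzylation and mono-O-methylation of a phloroglucinol, which are the very contests listed above.

**Alternative 2:** the biomimetic route. The disconnection is C6–CH2. The forward step is late alkylation of (2R)-sakuranetin A3 by the ortho-quinone methide A4.
- C6 and C8 of A3 are both ortho or para to two oxygen donors, and C8 is not more hindered than C6. Mixtures of the 6-, 8- and 6,8-substituted series are expected, besides O-alkylation and [4+2] chroman formation.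
- Generating A4 needs heat, acid or base, and each of these opens ring C and racemises C2.
- A3 belongs to the unnatural (R) series and would have to be made by asymmetric synthesis first, so nothing is saved.

**Alternative 3:** one aromatic ring from another. Ring A is made from the 2-pyranone A5 by base-induced intramolecular Claisen condensation of the side-chain methylene onto the lactone carbonyl, which gives the acylphloroglucinol A6. The move does fix benzyl and OMe regiospecifically. However, the lactone carbonyl oxygen and the ring oxygen both emerge as free phenols flanking the acyl group, so the choice of which becomes O1 remains open. A6 then falls back on the chalcone route of alternative 1 with all its problems. A5 also needs several steps, more than the key step would win.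

Key step: step 3

Remark on the chemistry: the configuration is taken from the SMILES string, which reads (2R). Compounds 1, 2, 6 and 15 are taken as catalogue compounds.

## Route

Step 1
Reactants: 1 trichloroethylene; 2 1-(benzyloxy)-2-(bromomethyl)benzene
Product: 5 1-(benzyloxy)-2-(3-methoxyprop-2-yn-1-yl)benzene, via dichlorovinyl methyl ether 3 (not isolated), via lithium methoxyacetylide 4 (not isolated)
Conditions: KH, MeOH, THF, 0 °C to rt, then 1; n-BuLi, −78 to −40 °C; then 2, DMPU, −78 °C to rt; chromatography on base-washed support
Reagents that add atoms: methanol, CO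
Why: Methoxide adds to 1 by elimination–addition to give 3, n-BuLi then effects dehydrochlorination and chlorine–lithium exchange to 4, and 4 is alkylated by the reactive benzylic bromide 2 (the standard one-pot alkynyl ether synthesis from an alcohol and trichloroethylene). The methyl ynol ether has no β-hydrogen in its alkoxy group and so cannot fragment by a retro-ene reaction in the hot stage of step 3.

Step 2
Reactants: 6 comanic acid (4-oxo-4H-pyran-2-carboxylic acid)
Product: 8 2-(2-diazoacetyl)-4H-pyran-4-one, via comanoyl chloride 7 (not isolated)
Conditions: (COCl)2, cat. DMF, CH2Cl2, 0 °C to rt, evaporate; CH2N2 (excess), Et2O–THF, −10 to 0 °C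
Reagents that add atoms: diazomethane, C=[N+]=[N-]; oxalyl chloride, O=C(Cl)C(=O)Cl (chlorine of 7 only, lost again in 8)
Why: This is the acylation of diazomethane by an acid chloride, the first stage of the Arndt–Eistert sequence, with a second equivalent taking up HCl. The C=C bonds of the 4-pyranone belong to a cross-conjugated, partly aromatic vinylogous ester and should be slower dipolarophiles than the acid chloride is an acylating agent, so low temperature and short contact should favour 8.

Step 3
Reactants: 8 2-(2-diazoacetyl)-4H-pyran-4-one; 5 1-(benzyloxy)-2-(3-methoxyprop-2-yn-1-yl)benzene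
Product: 13 6-[2-(benzyloxy)benzyl]-5-hydroxy-7-methoxy-4H-chromen-4-one, via pyranonylketene 9 (not isolated), via vinylcyclobutenone 10 (not isolated), via dienylketene 11 (not isolated), via dienone tautomer 12 (not isolated)
Conditions: 5 (1.5 equiv), hν (365 nm LED, Pyrex), degassed ClCH2CH2Cl, 20 °C; then PhMe, 110 °C
Reagents that add atoms: none
Why: Long-wave light expels N2 from 8 with a concerted 1,2-shift of the pyranonyl group (photochemical Wolff rearrangement), which makes the C8–C8a bond and gives the vinylketene 9. The ynol ether 5 is polarised so that its carbon bearing CH2Ar is the nucleophile; it attacks the ketene carbonyl carbon, and the [2+2] cycloaddition (bonds C5–C6 and C7–C8) gives 10 with CH2Ar next to the future phenol carbon and OMe on C7, which settles the whole regiochemical question of ring A. Heat (and the light) opens 10 by reversible 4π electrocyclic cleavage of C5–C8, and the rotamer with the pyranonyl group turned inward, 11, is drained irreversibly by the next event. Ring A closes by a thermal disrotatory 6π electrocyclisation of 11 in which pyranone C3, the nucleophilic β-carbon of the enol ether, bonds to the electrophilic ketene carbon (bond C4a–C5) to give 12, whose C4a–H lies between two carbonyl groups and enolises at once to the chelated phenol 13. The closest known reaction type is the Danheiser benzannulation in its diazo ketone form, established for alkenyl, aryl and heteroaryl diazomethyl ketones with alkoxy-, siloxy- and aminoalkynes; here the C2=C3 bond of the 4-pyranone takes the part of the alkene. Site selectivity is secured by the substrate: pyranone C2 has O1 on one side and C3 on the other, so only one 6π closure exists and the new OH must end up peri to C4=O, and the ketenyl group and C4 stand trans on C2=C3, so that an oxa-6π closure to a 2-pyranone is geometrically barred. No stereocentre is created in 13 (C8 of 10 and C4a of 12 are transient and racemic). Chemoselectivity rests on three points: 365 nm light addresses the diazo ketone band and spares the short-wave band of the 4-pyranone, the methyl ynol ether cannot lose an alkene by retro-ene reaction at 110 °C, and the hydrogen-bonded 5-OH of 13 is too poor a nucleophile to be acylated by 9.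

Step 4
Reactants: 13 6-[2-(benzyloxy)benzyl]-5-hydroxy-7-methoxy-4H-chromen-4-one
Product: 14 5-(benzyloxy)-6-[2-(benzyloxy)benzyl]-7-methoxy-4H-chromen-4-one
Conditions: BnBr, K2CO3, cat. n-Bu4NI, DMF, 60 °C
Reagents that add atoms: benzyl bromide, BrCc1ccccc1
Why: This is a Williamson ether synthesis on the only acidic OH; warming in DMF overcomes the hydrogen bond and the flanking CH2Ar group, and dry carbonate does not open the chromone. The ether removes the O,O-chelating and protic peri-hydroxy ketone that would tie up rhodium and protonate aryl–rhodium in step 5, and it leaves in step 6 together with the other benzyl groups.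

Step 5
Reactants: 14 5-(benzyloxy)-6-[2-(benzyloxy)benzyl]-7-methoxy-4H-chromen-4-one; 15 4-(benzyloxy)phenylboronic acid
Product: 16 (2R)-5-(benzyloxy)-6-[2-(benzyloxy)benzyl]-2-[4-(benzyloxy)phenyl]-7-methoxy-2,3-dihydro-4H-chromen-4-one
Conditions: 15 (2 equiv), cat. [Rh(OH)(cod)]2, cat. (R)-MeO-F12-BIPHEP [(R)-(6,6'-dimethoxybiphenyl-2,2'-diyl)bis(bis(3,4,5-trifluorophenyl)phosphine)], PhMe, H2O (few equiv), 30 °C
Reagents that add atoms: none
Why: This is a Hayashi–Miyaura reaction (rhodium-catalysed asymmetric 1,4-addition of an arylboronic acid), a reaction type known for chromones, 5,7-dioxygenated ones included. C2 is set by face-selective insertion of C2=C3 into the aryl–rhodium bond inside the chiral pocket of the diphosphine. (S)-biaryl diphosphines give (S)-3-arylcyclohexanones, which correspond in space to (2S)-flavanones, so the (R)-ligand should give (2R) (the antipode is equally available should the sense be opposite), and the electron-poor ligand speeds insertion and protonation of the rhodium enolate before it can expel the aryloxide.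

Step 6
Reactants: 16 (2R)-5-(benzyloxy)-6-[2-(benzyloxy)benzyl]-2-[4-(benzyloxy)phenyl]-7-methoxy-2,3-dihydro-4H-chromen-4-one
Product: 17 (+)-methylphelligrin A, (2R)-5-hydroxy-6-(2-hydroxybenzyl)-2-(4-hydroxyphenyl)-7-methoxy-2,3-dihydro-4H-chromen-4-one
Conditions: H2 (1 atm), Pd/C, EtOAc–EtOH, rt, stopped at full conversion
Reagents that add atoms: none
Why: Catalytic hydrogenolysis of three aryl benzyl ethers under neutral conditions should leave C2 untouched by enolisation, ring opening or ionisation. The cyclic secondary C2–O1 ether, the electron-rich chelated ketone and the diarylmethane CH2 react much more slowly than primary O-benzyl groups.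

## Compound list

1 | trichloroethylene | ClC=C(Cl)Cl | starting material
2 | 1-(benzyloxy)-2-(bromomethyl)benzene | BrCc1ccccc1OCc1ccccc1 | starting material
3 | (E)-1,2-dichloro-1-methoxyethene | CO/C(Cl)=C\Cl | intermediate
4 | lithium methoxyacetylide | [Li]C#COC | intermediate
5 | 1-(benzyloxy)-2-(3-methoxyprop-2-yn-1-yl)benzene | COC#CCc1ccccc1OCc1ccccc1 | intermediate
6 | comanic acid (4-oxo-4H-pyran-2-carboxylic acid) | OC(=O)c1cc(=O)cco1 | starting material
7 | 4-oxo-4H-pyran-2-carbonyl chloride | ClC(=O)c1cc(=O)cco1 | intermediate
8 | 2-(2-diazoacetyl)-4H-pyran-4-one | [N-]=[N+]=CC(=O)c1cc(=O)cco1 | intermediate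
9 | 2-(2-oxoethenyl)-4H-pyran-4-one (pyranonylketene) | O=C=Cc1cc(=O)cco1 | intermediate
10 | 2-[2-(benzyloxy)benzyl]-3-methoxy-4-(4-oxo-4H-pyran-2-yl)cyclobut-2-en-1-one (racemic) | COC1=C(Cc2ccccc2OCc2ccccc2)C(=O)C1c1cc(=O)cco1 | intermediate
11 | (3E)-2-[2-(benzyloxy)benzyl]-3-methoxy-4-(4-oxo-4H-pyran-2-yl)buta-1,3-dien-1-one | O=C=C(Cc1ccccc1OCc1ccccc1)/C(OC)=C\c1cc(=O)cco1 | intermediate
12 | 6-[2-(benzyloxy)benzyl]-7-methoxy-4H-chromene-4,5(4aH)-dione (racemic) | COC1=C(Cc2ccccc2OCc2ccccc2)C(=O)C2C(=O)C=COC2=C1 | intermediate
13 | 6-[2-(benzyloxy)benzyl]-5-hydroxy-7-methoxy-4H-chromen-4-one | COc1cc2occc(=O)c2c(O)c1Cc1ccccc1OCc1ccccc1 | intermediate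
14 | 5-(benzyloxy)-6-[2-(benzyloxy)benzyl]-7-methoxy-4H-chromen-4-one | COc1cc2occc(=O)c2c(OCc2ccccc2)c1Cc1ccccc1OCc1ccccc1 | intermediate
15 | 4-(benzyloxy)phenylboronic acid | OB(O)c1ccc(OCc2ccccc2)cc1 | starting material
16 | (2R)-5-(benzyloxy)-6-[2-(benzyloxy)benzyl]-2-[4-(benzyloxy)phenyl]-7-methoxy-2,3-dihydro-4H-chromen-4-one | COc1cc2c(c(OCc3ccccc3)c1Cc1ccccc1OCc1ccccc1)C(=O)C[C@H](c1ccc(OCc3ccccc3)cc1)O2 | intermediate
17 | (+)-methylphelligrin A, (2R)-5-hydroxy-6-(2-hydroxybenzyl)-2-(4-hydroxyphenyl)-7-methoxy-2,3-dihydro-4H-chromen-4-one | COc1cc2c(c(O)c1Cc1ccccc1O)C(=O)C[C@H](c1ccc(O)cc1)O2 | target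

## Step count and risk

Total step count: 6. The longest linear sequence is 5 steps: steps 2, 3, 4, 5 and 6 from 6, or equally steps 1, 3, 4, 5 and 6 from 1.

**Step 3 (key step).**
- **Risk.** The ketene may be lost to paths other than the [2+2] cycloaddition: dimerisation, capture by traces of water, or interception of a carbene-like state by the alkyne. The pyranone may also suffer skeletal photochemistry. Finally, the vinylogous-ester-type cyclobutenone may resist 4π opening below the temperature at which the ynol ether degrades.
- **Fallback.** Ring construction is abandoned in favour of a cross-coupling on a preformed ring A. From 2, zinc insertion (Zn dust, LiCl, THF) gives [2-(benzyloxy)benzyl]zinc bromide F1. Purchased 5-hydroxy-7-methoxy-4H-chromen-4-one F2 is iodinated ortho to the chelated phenol through its thallium phenoxide (I2, TlOAc, CH2Cl2) to 5-hydroxy-6-iodo-7-methoxy-4H-chromen-4-one F3. Negishi coupling of F1 with F3 (Pd(OAc)2, SPhos, THF) comes back to the route at 13.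

**Step 5.**
- **Risk.** Insertion into the electron-rich 5,7-dialkoxychromone may be slow, so that protodeboronation of the electron-rich boronic acid overtakes it. Enantiomeric purity may be lost through expulsion of the aryloxide from the rhodium enolate and reclosure. A second aryl group may add 1,2 to the product ketone.
- **Fallback.** C2 is set by C–H instead of C–C bond formation. From 14 and 15, an oxidative boron-Heck arylation (Pd(OCOCF3)2, 1,10-phenanthroline, O2, DMF) gives 5-(benzyloxy)-6-[2-(benzyloxy)benzyl]-2-[4-(benzyloxy)phenyl]-7-methoxy-4H-chromen-4-one F4. Asymmetric hydrogenation follows ([Ru(cod)(2-methylallyl)2], the chiral imidazolinium salt SINpEt·HBF4 in the antipode that gives the (2R) series, KOt-Bu, H2). It gives the cis alcohol (2R,4R)-5-(benzyloxy)-6-[2-(benzyloxy)benzyl]-2-[4-(benzyloxy)phenyl]-7-methoxychroman-4-ol F5. Dess–Martin oxidation comes back to the route at 16.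

**Step 2.**
- **Risk.** Diazomethane may add as a dipole to the C2=C3 bond, which is activated by two carbonyl groups. The chlorinating agent may activate the C4 carbonyl (chloropyrylium formation).
- **Fallback.** Both the acid chloride and diazomethane are avoided. From 6, amide coupling (MeNHOMe·HCl, EDC, CH2Cl2) gives N-methoxy-N-methyl-4-oxo-4H-pyran-2-carboxamide F6. MeMgBr (THF, −78 °C) gives 2-acetyl-4H-pyran-4-one F7, whose acetyl group is its only enolisable site. Trifluoroacetylation (LiHMDS, then CF3CO2CH2CF3) gives 4,4,4-trifluoro-1-(4-oxo-4H-pyran-2-yl)butane-1,3-dione F8. Detrifluoroacetylative diazo transfer (MsN3, Et3N, H2O, MeCN) comes back to the route at 8.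

**Step 1.**
- **Risk.** Alkylation of the acetylide may be sluggish. Base may isomerise the doubly activated CH2 group from propargyl to allenyl. The ynol ether may be hydrated on an acidic support during purification.
- **Fallback.** The triple bond is made by elimination instead of alkylation. From 2, alkylation of the lithium enolate of methyl acetate (LDA, THF, −78 °C) gives methyl 3-[2-(benzyloxy)phenyl]propanoate F9. Enolisation and O-phosphorylation (LDA, ClP(O)(OEt)2) give diethyl {3-[2-(benzyloxy)phenyl]-1-methoxyprop-1-en-1-yl} phosphate F10. Elimination with t-BuLi (THF, −78 °C) comes back to the route at 5.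

**Step 6.**
- **Risk.** The hindered 5-O-benzyl group may cleave slowly and force long exposure. The benzylic C2–O1 bond could then be hydrogenolysed, or the ketone reduced.
- **Fallback.** Hydrogenolysis is replaced by Lewis acid dealkylation with a cation scavenger (BCl3, pentamethylbenzene, CH2Cl2, −78 °C). It sets out from 16 and comes back directly at 17. Chelation to C4=O speeds the cleavage at O5, the unchelated 7-OMe should stay, and the low temperature should keep ring C closed.

## Further compounds

F1 | step 3 | [2-(benzyloxy)benzyl]zinc bromide | Br[Zn]Cc1ccccc1OCc1ccccc1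
F2 | step 3 | 5-hydroxy-7-methoxy-4H-chromen-4-one | COc1cc(O)c2c(=O)ccoc2c1
F3 | step 3 | 5-hydroxy-6-iodo-7-methoxy-4H-chromen-4-one | COc1cc2occc(=O)c2c(O)c1I
F4 | step 5 | 5-(benzyloxy)-6-[2-(benzyloxy)benzyl]-2-[4-(benzyloxy)phenyl]-7-methoxy-4H-chromen-4-one | COc1cc2oc(-c3ccc(OCc4ccccc4)cc3)cc(=O)c2c(OCc2ccccc2)c1Cc1ccccc1OCc1ccccc1
F5 | step 5 | (2R,4R)-5-(benzyloxy)-6-[2-(benzyloxy)benzyl]-2-[4-(benzyloxy)phenyl]-7-methoxychroman-4-ol | COc1cc2c(c(OCc3ccccc3)c1Cc1ccccc1OCc1ccccc1)[C@H](O)C[C@H](c1ccc(OCc3ccccc3)cc1)O2
F6 | step 2 | N-methoxy-N-methyl-4-oxo-4H-pyran-2-carboxamide | CON(C)C(=O)c1cc(=O)cco1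
F7 | step 2 | 2-acetyl-4H-pyran-4-one | CC(=O)c1cc(=O)cco1
F8 | step 2 | 4,4,4-trifluoro-1-(4-oxo-4H-pyran-2-yl)butane-1,3-dione | O=C(CC(=O)C(F)(F)F)c1cc(=O)cco1
F9 | step 1 | methyl 3-[2-(benzyloxy)phenyl]propanoate | COC(=O)CCc1ccccc1OCc1ccccc1
F10 | step 1 | diethyl {3-[2-(benzyloxy)phenyl]-1-methoxyprop-1-en-1-yl} phosphate | CCOP(=O)(OCC)OC(OC)=CCc1ccccc1OCc1ccccc1
F0 | step 6 | none | none
A1 | alternative 1 | 1-[2,6-dihydroxy-3-(2-hydroxybenzyl)-4-methoxyphenyl]ethan-1-one | COc1cc(O)c(C(C)=O)c(O)c1Cc1ccccc1O
A2 | alternative 1 | (E)-1-[2,6-dihydroxy-3-(2-hydroxybenzyl)-4-methoxyphenyl]-3-(4-hydroxyphenyl)prop-2-en-1-one | COc1cc(O)c(C(=O)/C=C/c2ccc(O)cc2)c(O)c1Cc1ccccc1O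
A3 | alternative 2 | (2R)-sakuranetin, (2R)-5-hydroxy-2-(4-hydroxyphenyl)-7-methoxy-2,3-dihydro-4H-chromen-4-one | COc1cc2c(c(O)c1)C(=O)C[C@H](c1ccc(O)cc1)O2
A4 | alternative 2 | 6-methylidenecyclohexa-2,4-dien-1-one (ortho-quinone methide) | C=C1C=CC=CC1=O
A5 | alternative 3 | 3-[2-(benzyloxy)benzyl]-4-methoxy-6-(2-oxopropyl)-2H-pyran-2-one | COc1cc(CC(C)=O)oc(=O)c1Cc1ccccc1OCc1ccccc1
A6 | alternative 3 | 1-{3-[2-(benzyloxy)benzyl]-2,6-dihydroxy-4-methoxyphenyl}ethan-1-one | COc1cc(O)c(C(C)=O)c(O)c1Cc1ccccc1OCc1ccccc1
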